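The runs are simulated from invented constants; the scatter is artificial.

At the first reading, 19 s after mixing, the grey run holds 29.5 mM of Pdt and the blue run 24.6 mM, a ratio of 1.20, though grey was charged with twice the Sbt at equal [Ptn]. Two chemists dispute what this means.

| flask | Sbt | Ptn | time |
|---|---|---|---|
| blue | 200 mM | 400 mM |  |
| green | 80.0 mM | 280 mM |  |
| grey | 400 mM | 400 mM |  |
| teal | 600 mM | 1200 mM | 95 s |

| blue run: time / s | blue run: [Pdt] / mM | green run: time / s | green run: [Pdt] / mM | grey run: time / s | grey run: [Pdt] / mM |
|---|---|---|---|---|---|
| 19 | 24.6 | 19 | 11.4 | 19 | 29.5 |
| 38 | 45.5 | 38 | 16.3 | 38 | 53.7 |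
| 57 | 64.0 | 57 | 20.9 | 57 | 78.2 |
| 76 | 78.6 | 76 | 28.6 | 76 | 99.0 |
| 95 | 92.4 | 95 | 33.5 | 95 | 116.9 |

(scatter of a reading: 1 mM)

- Overall: Sbt + Ptn -> Pdt.
- Constant volume, constant temperature.
- What is held in complexes is read along with the free species.
- "The second partner" is Ptn.
- An order is taken over about fifteen percent of the charge, up and down.

1. the exponent of [Ptn] in the starting rate at the charge of the blue run (at the point where two percent of the Sbt have become Pdt)
2. the exponent of [Sbt] in the starting rate at the charge of the blue run (at the point where two percent of the Sbt have become Pdt) (one fixed amount of Pdt, the same in the runs compared)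
3. the green run starts with 120 mM less of Sbt and of Ptn than the blue run, and with no Pdt. Compared where both hold the same amount of Sbt, once fifteen percent of what the green run was charged with has turned into Pdt, is the green run faster, slower or alike (within a tenth)?
4. Pdt in the teal run at 95 s, as a share of the Sbt charged
5. which of these the readings show (the second partner is lost in pairs / nothing beyond the main steps / the two partners rest in a complex / the product binds the substrate)

Both reckon with the loss constant, a pseudo-first-order constant: minus the logarithm of the share of charged Sbt not yet turned into Pdt, divided by the time. It is the share of the remaining Sbt, bound forms counted, that turns each second. In the blue run it is 0.00691 s⁻¹ at the first reading and 0.00653 s⁻¹ at the last, so it is nearly constant and I freeze it. Pdt then comes to half of the Sbt charged at ln(2) over the constant, which is 106 s in the blue run, past its last reading. The green run's last reading gives 0.00571 s⁻¹, and so 121 s.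

The first chemist holds a plain law, first order in [Sbt] and second order in [Ptn], so that the constant follows [Ptn] squared. The teal run has 3.00 times the blue [Ptn], so he multiplies by 9.00, reaches 0.0587 s⁻¹, and expects 99.6% of the teal Sbt as Pdt at 95 s.

The second chemist points to the first reading, where the grey run has turned 29.5 mM of its 400 mM of Ptn into Pdt and the blue run 24.6 mM of its 400 mM, so that under the plain law the two constants should nearly match there. The constant read at that point in the grey run is 0.00403 s⁻¹, lower than the blue run's 0.00691 s⁻¹ by a ratio of 0.583. She holds that Sbt and Ptn rest in a complex, the resting state, so that extra Sbt ties up Ptn. My own reckoning sides with her: it puts the teal constant below 0.0587 s⁻¹, though it gives no teal share of its own.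

The forecast, which is hers and opens with “The early rates do not fit simple behaviour.”, gives 1.7 for ord_R, 0.5 for ord_S, "alike", 86% and "the two partners rest in a complex".

The simulation gives 1.5, 0.51, "alike", 82.8% and "the two partners rest in a complex".

    Sbt + Ptn → Pdt (0.01660 M⁻¹ s⁻¹)
    Sbt + 2 Ptn → Pdt + Ptn (0.2690 M⁻² s⁻¹)
    Sbt + Ptn ⇌ Sbt.Ptn, settled at all times (8.670 M⁻¹)

The frozen times stand against 107 s for the blue run and 121 s for the green run. The teal constant comes to 0.0185 s⁻¹, or 2.83 times blue's rather than 9.00, due to the association of Sbt with Ptn. The plain law belongs to a flask without Sbt.Ptn: there the order in [Sbt] at the blue charge is 1.0, not 0.51. The teal run with the association taken away gives >99.9% of its Sbt as Pdt at 95 s, against 82.8% with it.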